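The closed, stirred vessel held substrate and coupling partner at constant temperature, and I wanted the height and time of the mono adduct's top.

| flask | substrate | coupling partner | remark | time |
|---|---|---|---|---|
| red | 0.36 M | 0.16 M | run made earlier |  |
| ochre | 0.36 M | 0.65 M | run made earlier |  |
| blue | 0.18 M | 0.324 M | run made earlier |  |
| flask | 0.36 M | 0.324 M |  | 80 min |

| run | time / min | mono adduct / % | substrate / % |
|---|---|---|---|
| red | 1.00 | 4 | 96 |
| red | 4.00 | 8 | 82 |
| red | 15.0 | 7 | 66 |
| red | 50.0 | 0 | 61 |
| ochre | 1.00 | 12 | 79 |
| ochre | 4.00 | 19 | 42 |
| ochre | 15.0 | 9 | 12 |
| ochre | 50.0 | 2 | 0 |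
| blue | 1.00 | 8 | 87 |
| blue | 4.00 | 11 | 63 |
| blue | 15.0 | 10 | 28 |
| blue | 50.0 | 4 | 4 |

(each reading ± 1.5 percentage points)

- the best time, 80 min at the latest, for mono adduct
- the amount of mono adduct, in percent of the substrate charged, at that time



Mono adduct is made while substrate is used and lost while it stands, so at its top the two rates balance: a quasi-steady-state reckoning. In the ochre run, counting one coupling partner per substrate, the fall between the first two readings gave k = 0.00691 M⁻¹ s⁻¹. Red and ochre share the flask's substrate charge and both read highest at 4.00 min, so I took that reading as their top. Mono adduct there, divided by k·c(substrate)·c(coupling partner), gave 2.47 min and 2.47 min. Their mean is the hold-up time, mono adduct at its top over the fraction of substrate used per minute at that moment: 2.47 min.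

Integrating the same rate law to 4.00 min gave the flask c(substrate) = 0.237 M, and the hold-up time turned that into 13.5%. My second way was blue, with the flask's partner charge but half its substrate charge, which read 11% at 4.00 min. The two parted, so I tested blue. Balance there would stand at 16.6% at 4.00 min, above the reading, and at 5.58% at 15.0 min, below it. By this reckoning blue's top lay between those readings, so I did not read that number as a top, and this was the way that cheated. I kept the hold-up reckoning, near 4.00 min.

The forecast said 13% at 4.5 min: “The peak comes early”.

The flask gave 13.2% at 4.28 min, and at 4.45 min the rate of making mono adduct over the rate of using it stood at 0.975.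

    coupling partner + mono adduct → double product + by-product (k = 0.00590 M⁻¹ s⁻¹)
    substrate + coupling partner → mono adduct + by-product (k = 0.00500 M⁻¹ s⁻¹)
    coupling partner + other mono adduct → double product + by-product (k = 0.00180 M⁻¹ s⁻¹)
    mono adduct → over-reaction product (k = 0.00190 s⁻¹)
    substrate + coupling partner → other mono adduct + by-product (k = 0.00210 M⁻¹ s⁻¹)
    mono adduct ⇌ isomer of the product (K = 2.20, k = 0.00160 s⁻¹)
    coupling partner → decomposed reagent (k = 9.40 × 10⁻⁵ s⁻¹)

With the flask's own substrate and partner at 4.28 min, the hold-up time gives 11.7%, 1.5 percentage points under the result; the hold-up time was read with one partner counted per substrate, and this partner figure is not counted so. For the neighbour with 0.13 M of coupling partner, the same reckoning at 4.00 min gives 6.54%. That flask gave 6.74%.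

(Readings and results were computed on assumed constants; noise was put on by code.)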